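**Plan**

- Retrosynthetic cuts, in order: the S–O bond of the sulfate; the O–CH3 bond protecting the oxygen on carbon 1 of ring A; the two ring A C–Br bonds (carbons 3 and 5) together with a temporary C–N bond at carbon 4; the aryl C–O bond between carbon 6 of ring A and the ring B oxygen; the ring C C–I bond (back to a nitro group); the aryl C–O bond between ring C and the other ring B oxygen; the three ring B C–Br bonds (back to guaiacol).
- Forward order: guaiacol is tribrominated (ring B), ring C is joined by SNAr and its nitro group is exchanged for iodine, demethylation frees the second ring B oxygen, and ring A is attached from an aryl(trimethoxyphenyl)iodonium salt. Nitro reduction, double bromination, deamination, demethylation and sulfation follow. All three benzene rings are bought; no ring is built.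
- Enabling feature: on ring A (carbon 1 = C–OSO3H, carbon 6 = C–O–ring B) the bromines sit at carbons 3 and 5, both meta to the oxygen on carbon 1 and on either side of the C–H at carbon 4. Carbon 4 is para to carbon 1, so an NH2 group placed there has its para position blocked by oxygen and only carbons 3 and 5 free as ortho carbons; it is afterwards replaced by hydrogen.
- Stereochemistry: the target is achiral, so only regiochemistry has to be controlled.

Key step: step 9

Assumption: the target is taken in the protonation state drawn (free aryl hydrogen sulfate), so the pyridinium salt from the sulfation is passed through an acidic cation-exchange resin in the cold; the free acid is expected to hydrolyse if warmed.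

**Route**

Step 1
Reactants: 1 guaiacol
Product: 4 2,3,4-tribromo-6-methoxyphenol, via 4-bromoguaiacol 2 (not isolated), via 4,5-dibromoguaiacol 3 (not isolated)
Conditions: Br2 (3.0 equiv), AcOH, 15 °C → rt; recrystallisation
Reagents that add atoms: bromine, BrBr
Why: Electrophilic aromatic bromination in which the free OH directs para and then ortho and the OMe directs para, so bromine should enter the three carbons away from the methoxy group and leave the C–H next to OMe (ortho to OMe only, meta to OH) untouched at this stoichiometry.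

Step 2
Reactants: 4 2,3,4-tribromo-6-methoxyphenol; 5 4-bromo-1-fluoro-2-nitrobenzene
Product: 6 1,2,3-tribromo-4-(4-bromo-2-nitrophenoxy)-5-methoxybenzene
Conditions: K2CO3, DMF, 80 °C
Reagents that add atoms: none
Why: SNAr through a Meisenheimer adduct, in which the fluoride ortho to the nitro group is displaced by the phenoxide while the unactivated aryl bromides stay inert.

Step 3
Reactants: 6 1,2,3-tribromo-4-(4-bromo-2-nitrophenoxy)-5-methoxybenzene
Product: 7 5-bromo-2-(2,3,4-tribromo-6-methoxyphenoxy)aniline
Conditions: Fe powder, AcOH, EtOH, 70 °C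
Reagents that add atoms: none
Why: Béchamp-type nitro reduction by zerovalent iron in acid, which proceeds by electron transfer to the nitro group and, unlike catalytic hydrogenation, should leave the four C–Br bonds intact.

Step 4
Reactants: 7 5-bromo-2-(2,3,4-tribromo-6-methoxyphenoxy)aniline
Product: 9 1,2,3-tribromo-4-(4-bromo-2-iodophenoxy)-5-methoxybenzene, via arenediazonium tosylate 8 (not isolated)
Conditions: NaNO2, TsOH·H2O, KI, MeCN/H2O, 10 °C → rt
Reagents that add atoms: potassium iodide, [K+].[I-]
Why: Diazotisation followed by copper-free Sandmeyer-type iododediazoniation, in which iodide reduces the diazonium ion and the aryl radical is trapped by iodine; Pschorr-type closure onto ring B cannot compete because both ring B carbons ortho to the ether oxygen are substituted.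

Step 5
Reactants: 9 1,2,3-tribromo-4-(4-bromo-2-iodophenoxy)-5-methoxybenzene
Product: 11 3,4,5-tribromo-2-(4-bromo-2-iodophenoxy)phenol, via aryloxydibromoborane 10 (not isolated)
Conditions: BBr3 (3 equiv), CH2Cl2, −78 °C → rt; then H2O
Reagents that add atoms: none
Why: Lewis acid cleavage of an aryl methyl ether, in which bromide attacks the methyl carbon of the boron-complexed ether; the diaryl ether has no sp3 carbon to attack and should survive.

Step 6
Reactants: 12 2-iodo-4-nitroanisole; 13 1,3,5-trimethoxybenzene
Product: 15 (2-methoxy-5-nitrophenyl)(2,4,6-trimethoxyphenyl)iodonium tosylate, via hydroxy(tosyloxy)iodoarene 14 (not isolated)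
Conditions: mCPBA, TsOH·H2O, MeCN, 77 °C; then 1,3,5-trimethoxybenzene; Et2O trituration
Reagents that add atoms: p-toluenesulfonic acid (used as its monohydrate), Cc1ccc(cc1)S(=O)(=O)O
Why: One-pot diaryliodonium synthesis, in which the peracid oxidises the iodoarene to trivalent iodine and the resulting electrophile substitutes the very electron-rich trimethoxybenzene at carbon.

Step 7
Reactants: 11 3,4,5-tribromo-2-(4-bromo-2-iodophenoxy)phenol; 15 (2-methoxy-5-nitrophenyl)(2,4,6-trimethoxyphenyl)iodonium tosylate
Product: 16 1,2,3-tribromo-4-(4-bromo-2-iodophenoxy)-5-(2-methoxy-5-nitrophenoxy)benzene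
Conditions: K2CO3, MeCN, 55 °C
Reagents that add atoms: none
Why: Metal-free O-arylation of a phenoxide by a diaryliodonium salt (ligand exchange at iodine, then ligand coupling), in which the electron-poor, ortho-substituted nitroaryl group is transferred and the trimethoxyphenyl group acts as the dummy ligand; no transition metal is present to touch the C–I and C–Br bonds.

Step 8
Reactants: 16 1,2,3-tribromo-4-(4-bromo-2-iodophenoxy)-5-(2-methoxy-5-nitrophenoxy)benzene
Product: 17 4-methoxy-3-[3,4,5-tribromo-2-(4-bromo-2-iodophenoxy)phenoxy]aniline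
Conditions: Fe powder, AcOH, EtOH, 70 °C
Reagents that add atoms: none
Why: Béchamp-type reduction by zerovalent iron, chemoselective for the nitro group in the presence of aryl iodide and aryl bromides.

Step 9
Reactants: 17 4-methoxy-3-[3,4,5-tribromo-2-(4-bromo-2-iodophenoxy)phenoxy]aniline
Product: 19 2,6-dibromo-4-methoxy-3-[3,4,5-tribromo-2-(4-bromo-2-iodophenoxy)phenoxy]aniline, via monobromoaniline 18 (not isolated)
Conditions: NBS (2.05 equiv, in portions), MeCN, −10 °C → rt, dark
Reagents that add atoms: N-bromosuccinimide, O=C1CCC(=O)N1Br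
Why: Electrophilic aromatic substitution in which NBS delivers electrophilic bromine to the two carbons ortho to NH2 through arenium ions stabilised as iminium ions, first at the less hindered carbon 3 of ring A (also para to the aryloxy oxygen) to give 18 and then at carbon 5 between the amino and aryloxy groups. The closest known reaction is the ortho,ortho-dibromination of para-substituted anilines such as p-anisidine. No ring closes and no stereocentre forms. Ring selectivity is needed and should come from the amino group, which makes ring A far more nucleophilic than rings B and C, whose only donors are ether oxygens offset by three and two halogens. Site selectivity should follow because the para carbon of the aniline carries the methoxy group and carbon 2 of ring A is meta to nitrogen, leaving carbons 3 and 5 as the only activated positions. Low temperature and exact stoichiometry are meant to suppress oxidation of the electron-rich anisidine, and the dibromoaniline formed is deactivated enough to stop further bromination.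

Step 10
Reactants: 19 2,6-dibromo-4-methoxy-3-[3,4,5-tribromo-2-(4-bromo-2-iodophenoxy)phenoxy]aniline
Product: 21 1,5-dibromo-3-methoxy-2-[3,4,5-tribromo-2-(4-bromo-2-iodophenoxy)phenoxy]benzene, via arenediazonium hydrogen sulfate 20 (not isolated)
Conditions: NaNO2, conc. H2SO4, AcOH, 5–15 °C; then 50% aq. H3PO2, 0 °C → rt
Reagents that add atoms: none
Why: Diazotisation of the weakly basic 2,6-dibromoaniline by nitrosylsulfuric acid followed by hydrodediazoniation, a radical chain in which the aryl radical takes a hydrogen atom from H3PO2; chloride-free acid avoids halogen exchange ortho to the diazonium group, and the C–I and C–Br bonds are not reduced.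

Step 11
Reactants: 21 1,5-dibromo-3-methoxy-2-[3,4,5-tribromo-2-(4-bromo-2-iodophenoxy)phenoxy]benzene
Product: 23 3,5-dibromo-2-[3,4,5-tribromo-2-(4-bromo-2-iodophenoxy)phenoxy]phenol, via aryloxydibromoborane 22 (not isolated)
Conditions: BBr3 (3 equiv), CH2Cl2, −78 °C → 0 °C; then H2O
Reagents that add atoms: none
Why: Lewis acid demethylation of the aryl methyl ether by bromide attack on the methyl carbon, to which the two diaryl ether links and the aryl halides are inert.

Step 12
Reactants: 23 3,5-dibromo-2-[3,4,5-tribromo-2-(4-bromo-2-iodophenoxy)phenoxy]phenol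
Product: 25 3,5-dibromo-2-[3,4,5-tribromo-2-(4-bromo-2-iodophenoxy)phenoxy]phenyl hydrogen sulfate, via pyridinium aryl sulfate 24 (not isolated)
Conditions: SO3·pyridine (5 equiv), pyridine, 50 °C; then sulfonic acid cation-exchange resin (H+ form), MeOH/H2O, 0 °C; lyophilisation
Reagents that add atoms: sulfur trioxide–pyridine complex, O=S(=O)([O-])[n+]1ccccc1
Why: O-sulfonation of the phenol by amine-stabilised sulfur trioxide, a standard aryl sulfate synthesis, followed by cation exchange of pyridinium for a proton to give the free acid.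

**Compound list**

1 | guaiacol (2-methoxyphenol) | COc1ccccc1O | starting material
2 | 4-bromo-2-methoxyphenol (4-bromoguaiacol) | COc1cc(Br)ccc1O | intermediate
3 | 4,5-dibromo-2-methoxyphenol (4,5-dibromoguaiacol) | COc1cc(Br)c(Br)cc1O | intermediate
4 | 2,3,4-tribromo-6-methoxyphenol | COc1cc(Br)c(Br)c(Br)c1O | intermediate
5 | 4-bromo-1-fluoro-2-nitrobenzene | O=[N+]([O-])c1cc(Br)ccc1F | starting material
6 | 1,2,3-tribromo-4-(4-bromo-2-nitrophenoxy)-5-methoxybenzene | COc1cc(Br)c(Br)c(Br)c1Oc1ccc(Br)cc1[N+](=O)[O-] | intermediate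
7 | 5-bromo-2-(2,3,4-tribromo-6-methoxyphenoxy)aniline | COc1cc(Br)c(Br)c(Br)c1Oc1ccc(Br)cc1N | intermediate
8 | 5-bromo-2-(2,3,4-tribromo-6-methoxyphenoxy)benzenediazonium tosylate | COc1cc(Br)c(Br)c(Br)c1Oc1ccc(Br)cc1[N+]#N.Cc1ccc(cc1)S(=O)(=O)[O-] | intermediate
9 | 1,2,3-tribromo-4-(4-bromo-2-iodophenoxy)-5-methoxybenzene | COc1cc(Br)c(Br)c(Br)c1Oc1ccc(Br)cc1I | intermediate
10 | dibromo[3,4,5-tribromo-2-(4-bromo-2-iodophenoxy)phenoxy]borane | BrB(Br)Oc1cc(Br)c(Br)c(Br)c1Oc1ccc(Br)cc1I | intermediate
11 | 3,4,5-tribromo-2-(4-bromo-2-iodophenoxy)phenol | Oc1cc(Br)c(Br)c(Br)c1Oc1ccc(Br)cc1I | intermediate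
12 | 2-iodo-4-nitroanisole | COc1ccc(cc1I)[N+](=O)[O-] | starting material
13 | 1,3,5-trimethoxybenzene | COc1cc(OC)cc(OC)c1 | starting material
14 | 2-[hydroxy(tosyloxy)iodo]-1-methoxy-4-nitrobenzene | COc1ccc(cc1I(O)OS(=O)(=O)c1ccc(C)cc1)[N+](=O)[O-] | intermediate
15 | (2-methoxy-5-nitrophenyl)(2,4,6-trimethoxyphenyl)iodonium tosylate | COc1ccc(cc1[I+]c1c(OC)cc(OC)cc1OC)[N+](=O)[O-].Cc1ccc(cc1)S(=O)(=O)[O-] | intermediate
16 | 1,2,3-tribromo-4-(4-bromo-2-iodophenoxy)-5-(2-methoxy-5-nitrophenoxy)benzene | COc1ccc([N+](=O)[O-])cc1Oc1cc(Br)c(Br)c(Br)c1Oc1ccc(Br)cc1I | intermediate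
17 | 4-methoxy-3-[3,4,5-tribromo-2-(4-bromo-2-iodophenoxy)phenoxy]aniline | COc1ccc(N)cc1Oc1cc(Br)c(Br)c(Br)c1Oc1ccc(Br)cc1I | intermediate
18 | 2-bromo-4-methoxy-5-[3,4,5-tribromo-2-(4-bromo-2-iodophenoxy)phenoxy]aniline | COc1cc(Br)c(N)cc1Oc1cc(Br)c(Br)c(Br)c1Oc1ccc(Br)cc1I | intermediate
19 | 2,6-dibromo-4-methoxy-3-[3,4,5-tribromo-2-(4-bromo-2-iodophenoxy)phenoxy]aniline | COc1cc(Br)c(N)c(Br)c1Oc1cc(Br)c(Br)c(Br)c1Oc1ccc(Br)cc1I | intermediate
20 | 2,6-dibromo-4-methoxy-3-[3,4,5-tribromo-2-(4-bromo-2-iodophenoxy)phenoxy]benzenediazonium hydrogen sulfate | COc1cc(Br)c([N+]#N)c(Br)c1Oc1cc(Br)c(Br)c(Br)c1Oc1ccc(Br)cc1I.OS(=O)(=O)[O-] | intermediate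
21 | 1,5-dibromo-3-methoxy-2-[3,4,5-tribromo-2-(4-bromo-2-iodophenoxy)phenoxy]benzene | COc1cc(Br)cc(Br)c1Oc1cc(Br)c(Br)c(Br)c1Oc1ccc(Br)cc1I | intermediate
22 | dibromo{3,5-dibromo-2-[3,4,5-tribromo-2-(4-bromo-2-iodophenoxy)phenoxy]phenoxy}borane | BrB(Br)Oc1cc(Br)cc(Br)c1Oc1cc(Br)c(Br)c(Br)c1Oc1ccc(Br)cc1I | intermediate
23 | 3,5-dibromo-2-[3,4,5-tribromo-2-(4-bromo-2-iodophenoxy)phenoxy]phenol | Oc1cc(Br)cc(Br)c1Oc1cc(Br)c(Br)c(Br)c1Oc1ccc(Br)cc1I | intermediate
24 | pyridinium 3,5-dibromo-2-[3,4,5-tribromo-2-(4-bromo-2-iodophenoxy)phenoxy]phenyl sulfate | [O-]S(=O)(=O)Oc1cc(Br)cc(Br)c1Oc1cc(Br)c(Br)c(Br)c1Oc1ccc(Br)cc1I.c1cc[nH+]cc1 | intermediate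
25 | bromoiesol B sulfate, 3,5-dibromo-2-[3,4,5-tribromo-2-(4-bromo-2-iodophenoxy)phenoxy]phenyl hydrogen sulfate | O=S(=O)(O)Oc1cc(Br)cc(Br)c1Oc1cc(Br)c(Br)c(Br)c1Oc1ccc(Br)cc1I | target

**Step count and risks**

Total steps: 12. Longest linear sequence: 11 (steps 1–5 and 7–12; step 6 is a one-step side branch).

Steps most likely to fail:

Step 7. The ligand coupling at iodine may be slow with the crowded, weakly nucleophilic phenoxide of 11. The wrong aryl group may be transferred, or base may trigger an aryne pathway that scrambles the site of C–O bond formation. The fallback sets out from 11 and returns to the route at 16. It replaces the iodonium chemistry by an oxidative Chan–Lam coupling of 11 with commercial (2-methoxy-5-nitrophenyl)boronic acid (Cu(OAc)2, pyridine, 4 Å molecular sieves, CH2Cl2, air, rt). Divalent copper at room temperature is not expected to insert into the C–I or C–Br bonds, and the product is 16 itself, so no new compound is made.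

Step 9. The electron-rich anisidine may be oxidised by NBS. The second bromination at the crowded carbon 5 of ring A may stall, and forcing it may let bromination spill onto ring C. The fallback sets out from 12 and returns to the route at 21. It keeps the same amine-directed double bromination and deamination but runs them on the small ring A iodide before the ether bond is made. Reduction of 12 (Fe powder, AcOH, EtOH) should give 3-iodo-4-methoxyaniline F1. NBS (2 equiv, MeCN, 0 °C) should brominate this aniline through 2-bromo-5-iodo-4-methoxyaniline F2 to 2,6-dibromo-3-iodo-4-methoxyaniline F3. Diazotisation (NaNO2, H2SO4, AcOH) should give 2,6-dibromo-3-iodo-4-methoxybenzenediazonium hydrogen sulfate F4, and reduction with H3PO2 should then give 1,5-dibromo-2-iodo-3-methoxybenzene F5. Oxidation of this iodide (mCPBA, TsOH·H2O, MeCN) should give 1,5-dibromo-2-[hydroxy(tosyloxy)iodo]-3-methoxybenzene F6, and capture by 13 should give (2,4-dibromo-6-methoxyphenyl)(2,4,6-trimethoxyphenyl)iodonium tosylate F7. O-arylation of 11 with this salt (K2CO3, MeCN, 55 °C) should deliver 21 directly.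

Step 12. Sulfation of the crowded, electron-poor phenol may be incomplete, and the sulfate may be lost by acid-catalysed hydrolysis during cation exchange or concentration. The fallback sets out from 23 and returns to the route at 25. It goes through a neutral, chromatographable sulfate diester. The phenoxide of 23 (NaN(SiMe3)2, THF, −78 °C) is treated with isobutyl chlorosulfate to give isobutyl 3,5-dibromo-2-[3,4,5-tribromo-2-(4-bromo-2-iodophenoxy)phenoxy]phenyl sulfate F8. Sodium iodide in acetone at 55 °C removes the isobutyl group by bimolecular nucleophilic substitution at carbon to give sodium 3,5-dibromo-2-[3,4,5-tribromo-2-(4-bromo-2-iodophenoxy)phenoxy]phenyl sulfate F9. One equivalent of HCl in Et2O/MeOH at 0 °C, with filtration of the precipitated sodium chloride, should then give 25.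

**Further compounds**

F0 | step 7 | none | none
F1 | step 9 | 3-iodo-4-methoxyaniline | COc1ccc(N)cc1I
F2 | step 9 | 2-bromo-5-iodo-4-methoxyaniline | COc1cc(Br)c(N)cc1I
F3 | step 9 | 2,6-dibromo-3-iodo-4-methoxyaniline | COc1cc(Br)c(N)c(Br)c1I
F4 | step 9 | 2,6-dibromo-3-iodo-4-methoxybenzenediazonium hydrogen sulfate | COc1cc(Br)c([N+]#N)c(Br)c1I.OS(=O)(=O)[O-]
F5 | step 9 | 1,5-dibromo-2-iodo-3-methoxybenzene | COc1cc(Br)cc(Br)c1I
F6 | step 9 | 1,5-dibromo-2-[hydroxy(tosyloxy)iodo]-3-methoxybenzene | COc1cc(Br)cc(Br)c1I(O)OS(=O)(=O)c1ccc(C)cc1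
F7 | step 9 | (2,4-dibromo-6-methoxyphenyl)(2,4,6-trimethoxyphenyl)iodonium tosylate | COc1cc(Br)cc(Br)c1[I+]c1c(OC)cc(OC)cc1OC.Cc1ccc(cc1)S(=O)(=O)[O-]
F8 | step 12 | isobutyl 3,5-dibromo-2-[3,4,5-tribromo-2-(4-bromo-2-iodophenoxy)phenoxy]phenyl sulfate | CC(C)COS(=O)(=O)Oc1cc(Br)cc(Br)c1Oc1cc(Br)c(Br)c(Br)c1Oc1ccc(Br)cc1I
F9 | step 12 | sodium 3,5-dibromo-2-[3,4,5-tribromo-2-(4-bromo-2-iodophenoxy)phenoxy]phenyl sulfate | [Na+].[O-]S(=O)(=O)Oc1cc(Br)cc(Br)c1Oc1cc(Br)c(Br)c(Br)c1Oc1ccc(Br)cc1I
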